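The quinone ring is numbered C1 (C=O), C2 (N-acyl), C3 (H), C4 (C=O), C5 (trienyl), C6 (Cl). It is unmasked last from a 2-amido-4-methoxyphenol, and the C5 trienamide is cut at the C=C next to the ring into a C5 aldehyde and a six-carbon phosphonate already carrying the hydroxycyclopentenone amide (vinylogous Horner–Wadsworth–Emmons).
The route rests on the C2 nitrogen lying ortho to the C1 oxygen while C6, the other carbon ortho to that oxygen, bears chlorine. Nitrogen hung on the C1 oxygen as an N-tosyloxycarbamate can therefore reach only C2; a rhodium nitrenoid makes the C2–N bond and closes a temporary oxazolone ring, which is hydrolysed and N-acylated with (2E,4E,6R)-2,4,6-trimethyldeca-2,4-dienoic acid.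
The arene comes from 2-chloro-4-methoxyphenol by lithiation between Cl and OMe (the C5 carbon). The (6R) centre comes from an Evans methylation and the diene from two Wittig reactions. The phosphonate amide comes from ethyl sorbate and cyclopentane-1,3-dione.
Ring order: the benzene and cyclopentane rings are bought, the oxazolone ring is closed in step 8 and opened in step 9, and the benzene ring becomes the quinone ring in step 27.

Key step: step 8

Remark on the chemistry: the aminocyclopentanedione unit is drawn and handled as its enol tautomer, as in the target SMILES. Ring positions C1–C6 of all arene intermediates are those of the quinone defined above. TBS = tert-butyldimethylsilyl, TBSO = its oxy form.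

Step 1
Reactants: 1 2-chloro-4-methoxyphenol
Product: 2 tert-butyl(2-chloro-4-methoxyphenoxy)dimethylsilane
Conditions: TBSCl, imidazole, DMF, 25 °C
Reagents that add atoms: tert-butyldimethylsilyl chloride, CC(C)(C)[Si](C)(C)Cl
Why: Imidazole-promoted silylation masks the acidic phenol for the metalation as a bulky, weakly coordinating silyl ether that should not direct lithiation to C2.

Step 2
Reactants: 2 tert-butyl(2-chloro-4-methoxyphenoxy)dimethylsilane
Product: 4 3-(TBSO)-2-chloro-6-methoxybenzaldehyde, via aryllithium 3 (not isolated)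
Conditions: s-BuLi, TMEDA, THF, −78 °C; DMF, −78 to 0 °C; aq. NH4Cl
Reagents that add atoms: N,N-dimethylformamide, CN(C)C=O
Why: Directed ortho-metalation should remove the ring proton flanked by chlorine and methoxy (C5), the most acidic site through the combined inductive and coordinating effects of both neighbours, while −78 °C prevents attack at silicon and loss of LiCl to an aryne, and DMF then formylates the aryllithium.

Step 3
Reactants: 4 3-(TBSO)-2-chloro-6-methoxybenzaldehyde
Product: 5 [3-(TBSO)-2-chloro-6-methoxyphenyl]methanol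
Conditions: NaBH4, THF/EtOH, 0 °C
Reagents that add atoms: none
Why: Borohydride reduction of the aromatic aldehyde is fast at 0 °C and should leave the aryl chloride and the aryl silyl ether untouched.

Step 4
Reactants: 5 [3-(TBSO)-2-chloro-6-methoxyphenyl]methanol
Product: 6 tert-butyl{2-chloro-4-methoxy-3-[(TBSO)methyl]phenoxy}dimethylsilane
Conditions: TBSCl, imidazole, DMF, 25 °C
Reagents that add atoms: tert-butyldimethylsilyl chloride, CC(C)(C)[Si](C)(C)Cl
Why: Standard silylation of a primary benzylic alcohol gives the base-stable alkyl silyl ether that carries the C5 carbon through the nitrogen chemistry.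

Step 5
Reactants: 6 tert-butyl{2-chloro-4-methoxy-3-[(TBSO)methyl]phenoxy}dimethylsilane
Product: 7 2-chloro-4-methoxy-3-[(TBSO)methyl]phenol
Conditions: LiOAc (10 mol %), DMF/H2O (50:1), 60 °C
Reagents that add atoms: none
Why: Chemoselective desilylation, since acetate in moist DMF attacks silicon only where a phenoxide can leave, so the aryl silyl ether should be cleaved while the alkyl silyl ether stays.

Step 6
Reactants: 7 2-chloro-4-methoxy-3-[(TBSO)methyl]phenol
Product: 9 2-chloro-4-methoxy-3-[(TBSO)methyl]phenyl N-hydroxycarbamate, via imidazolide 8 (not isolated)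
Conditions: CDI, MeCN, 25 °C; then NH2OH·HCl, imidazole, 25 °C
Reagents that add atoms: 1,1'-carbonyldiimidazole, O=C(n1ccnc1)n1ccnc1; hydroxylamine hydrochloride, NO.Cl
Why: Acyl substitution in two stages, in which the phenol is carbonylated to the imidazole carboxylate and the imidazole, the better leaving group in the imidazolium buffer, is displaced by the nitrogen of hydroxylamine.

Step 7
Reactants: 9 2-chloro-4-methoxy-3-[(TBSO)methyl]phenyl N-hydroxycarbamate
Product: 10 2-chloro-4-methoxy-3-[(tert-butyldimethylsilyloxy)methyl]phenyl N-tosyloxycarbamate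
Conditions: TsCl (1.05 equiv), Et3N (1.05 equiv), Et2O, 0 °C
Reagents that add atoms: p-toluenesulfonyl chloride, Cc1ccc(cc1)S(=O)(=O)Cl
Why: O-sulfonylation of the N–OH group puts the leaving group on nitrogen, and the step is run cold with one equivalent of base because the product is base-sensitive.

Step 8
Reactants: 10 2-chloro-4-methoxy-3-[(tert-butyldimethylsilyloxy)methyl]phenyl N-tosyloxycarbamate
Product: 11 7-chloro-5-methoxy-6-[(tert-butyldimethylsilyloxy)methyl]-1,3-benzoxazol-2(3H)-one
Conditions: Rh2(OAc)4 (5 mol %), K2CO3 (3 equiv), CH2Cl2 (0.02 M), 25 °C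
Reagents that add atoms: none
Why: K2CO3 removes the acidic N–H of 10 and Rh2(OAc)4, a dimer of divalent rhodium, takes up the nitrogen with loss of tosylate to give an electrophilic rhodium nitrenoid held to the ring through the O–C(=O) unit; this adds to the ortho carbon C2, and the arenium ion (or the equivalent ring-fused aziridine) rearomatises by loss of the C2 proton. The closest known reaction type is the dirhodium-catalysed C–H amination of N-sulfonyloxycarbamates, which for aryl carbamates gives benzoxazol-2(3H)-ones, together with the thermal cyclisation of aryl azidoformates. The oxazolone ring is closed in a five-membered mode by formation of the N–C2 bond, the ring atoms being O, C(=O), N, C2 and C1. No stereocenter is formed. The step needs amination at C2 and not at C3, at the benzylic CH2 or at the methoxy group: the three-atom tether reaches only the two carbons ortho to the C1 oxygen, C6 carries chlorine, the other C–H bonds would require a strained bridged ring, and high dilution should suppress intermolecular amination. The C1 oxygen activates C2 toward the electrophilic nitrenoid.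

Step 9
Reactants: 11 7-chloro-5-methoxy-6-[(tert-butyldimethylsilyloxy)methyl]-1,3-benzoxazol-2(3H)-one
Product: 12 6-amino-2-chloro-4-methoxy-3-[(TBSO)methyl]phenol
Conditions: NaOH (2 M aq.), EtOH, 80 °C, argon; then neutralise to pH 7
Reagents that add atoms: none
Why: Alkaline hydrolysis of the cyclic carbamate, in which hydroxide opens the oxazolone at its carbonyl and the carbamate loses carbonate, should free the C1 phenol and the C2 amine while the alkyl silyl ether and the aryl chloride tolerate base; the air-sensitive aminophenol is used at once.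

Step 10
Reactants: 13 (R)-4-benzyloxazolidin-2-one; 14 hexanoyl chloride
Product: 16 (R)-4-benzyl-3-hexanoyloxazolidin-2-one, via N-lithio oxazolidinone 15 (not isolated)
Conditions: n-BuLi, THF, −78 °C; then 14, −78 to 0 °C
Reagents that add atoms: none
Why: N-Acylation of the lithiated Evans oxazolidinone with an acid chloride is a standard imide synthesis.

Step 11
Reactants: 16 (R)-4-benzyl-3-hexanoyloxazolidin-2-one
Product: 18 (R)-4-benzyl-3-[(2R)-2-methylhexanoyl]oxazolidin-2-one, via sodium enolate 17 (not isolated)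
Conditions: NaN(SiMe3)2, THF, −78 °C; MeI, −78 °C
Reagents that add atoms: iodomethane, CI
Why: Evans asymmetric alkylation, in which the chelated Z-enolate is methylated on the face opposite the benzyl group of the (R)-auxiliary, which should set the (R) configuration at C2 of the acyl chain (the later C6 of the dienamide); the major diastereomer is purified by chromatography.

Step 12
Reactants: 18 (R)-4-benzyl-3-[(2R)-2-methylhexanoyl]oxazolidin-2-one
Product: 19 (R)-2-methylhexan-1-ol
Conditions: LiBH4, MeOH (1 equiv), Et2O, 0 °C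
Reagents that add atoms: none
Why: Reductive cleavage of the imide by hydride attack at the exocyclic carbonyl should give the primary alcohol without touching the α-stereocenter and return the auxiliary.

Step 13
Reactants: 19 (R)-2-methylhexan-1-ol
Product: 20 (R)-2-methylhexanal
Conditions: TEMPO (10 mol %), PhI(OAc)2 (1.1 equiv), CH2Cl2, 25 °C
Reagents that add atoms: none
Why: The oxoammonium-mediated alcohol oxidation stops at the aldehyde under nearly neutral conditions, so the α-stereocenter should not epimerise; the volatile aldehyde is carried on at once as a solution.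

Step 14
Reactants: 20 (R)-2-methylhexanal
Product: 21 (2E,4R)-2,4-dimethyloct-2-enal
Conditions: Ph3P=C(CH3)CHO, toluene, 90 °C
Reagents that add atoms: 2-(triphenylphosphoranylidene)propanal, CC(C=O)=P(c1ccccc1)(c1ccccc1)c1ccccc1
Why: Wittig olefination with a stabilised formyl ylide should give the E-trisubstituted enal, which is too hindered and too deactivated by conjugation to be homologated a second time.

Step 15
Reactants: 21 (2E,4R)-2,4-dimethyloct-2-enal
Product: 22 ethyl (2E,4E,6R)-2,4,6-trimethyldeca-2,4-dienoate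
Conditions: Ph3P=C(CH3)CO2Et, toluene, 90 °C
Reagents that add atoms: ethyl 2-(triphenylphosphoranylidene)propanoate, CCOC(=O)C(C)=P(c1ccccc1)(c1ccccc1)c1ccccc1
Why: A second Wittig olefination with a stabilised ester ylide should give the new trisubstituted alkene with E geometry without involving the stereocenter.

Step 16
Reactants: 22 ethyl (2E,4E,6R)-2,4,6-trimethyldeca-2,4-dienoate
Product: 23 (2E,4E,6R)-2,4,6-trimethyldeca-2,4-dienoic acid
Conditions: LiOH, THF/MeOH/H2O, 50 °C; then aq. HCl
Reagents that add atoms: lithium hydroxide, [Li+].[OH-]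
Why: Saponification of the hindered conjugated ester needs only mild heating, and the allylic C6 stereocenter is not acidic under these conditions.

Step 17
Reactants: 12 6-amino-2-chloro-4-methoxy-3-[(TBSO)methyl]phenol; 23 (2E,4E,6R)-2,4,6-trimethyldeca-2,4-dienoic acid
Product: 25 (2E,4E,6R)-N-{3-chloro-2-hydroxy-5-methoxy-4-[(TBSO)methyl]phenyl}-2,4,6-trimethyldeca-2,4-dienamide, via acid chloride 24 (not isolated)
Conditions: 23, (COCl)2, DMF (cat.), CH2Cl2, 0 to 25 °C, evaporate; then 12, pyridine, CH2Cl2, −20 to 0 °C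
Reagents that add atoms: none
Why: Vilsmeier-type activation gives the acid chloride, which should acylate the amino group in preference to the hindered phenol flanked by chlorine (chemoselective N-acylation of an aminophenol).

Step 18
Reactants: 25 (2E,4E,6R)-N-{3-chloro-2-hydroxy-5-methoxy-4-[(TBSO)methyl]phenyl}-2,4,6-trimethyldeca-2,4-dienamide
Product: 26 (2E,4E,6R)-N-[3-chloro-2-hydroxy-4-(hydroxymethyl)-5-methoxyphenyl]-2,4,6-trimethyldeca-2,4-dienamide
Conditions: HF·pyridine, pyridine, THF, 0 to 25 °C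
Reagents that add atoms: none
Why: Fluoride-driven cleavage of the primary silyl ether under buffered conditions should avoid ionising the electron-rich benzylic alcohol and leave the dienamide intact.

Step 19
Reactants: 26 (2E,4E,6R)-N-[3-chloro-2-hydroxy-4-(hydroxymethyl)-5-methoxyphenyl]-2,4,6-trimethyldeca-2,4-dienamide
Product: 27 (2E,4E,6R)-N-(3-chloro-4-formyl-2-hydroxy-5-methoxyphenyl)-2,4,6-trimethyldeca-2,4-dienamide
Conditions: MnO2 (activated, excess), CH2Cl2, 25 °C
Reagents that add atoms: none
Why: MnO2 oxidation is selective for benzylic alcohols and stops at the aldehyde, and the phenol has no free ortho or para carbon for oxidative coupling.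

Step 20
Reactants: 28 ethyl (2E,4E)-hexa-2,4-dienoate (ethyl sorbate)
Product: 29 ethyl (2E,4E)-6-bromohexa-2,4-dienoate
Conditions: N-bromosuccinimide, dibenzoyl peroxide (cat.), PhCl, 100 °C
Reagents that add atoms: N-bromosuccinimide, O=C1CCC(=O)N1Br
Why: Wohl–Ziegler bromination, in which the pentadienyl radical formed at the terminal methyl is brominated at the terminus so that the conjugated E,E-dienoate is kept.

Step 21
Reactants: 29 ethyl (2E,4E)-6-bromohexa-2,4-dienoate
Product: 30 ethyl (2E,4E)-6-(diethoxyphosphoryl)hexa-2,4-dienoate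
Conditions: P(OEt)3, neat, 120 °C
Reagents that add atoms: triethyl phosphite, CCOP(OCC)OCC
Why: Michaelis–Arbuzov reaction of a primary allylic bromide with triethyl phosphite.

Step 22
Reactants: 30 ethyl (2E,4E)-6-(diethoxyphosphoryl)hexa-2,4-dienoate
Product: 31 (2E,4E)-6-(diethoxyphosphoryl)hexa-2,4-dienoic acid
Conditions: LiOH, THF/H2O, 0 °C; then aq. HCl to pH 3
Reagents that add atoms: lithium hydroxide, [Li+].[OH-]
Why: Saponification of the carboxylic ester at 0 °C, conditions under which phosphonate diethyl esters are inert.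

Step 23
Reactants: 32 cyclopentane-1,3-dione
Product: 33 2-(hydroxyimino)cyclopentane-1,3-dione
Conditions: NaNO2, aq. HCl, 0 °C
Reagents that add atoms: sodium nitrite, [Na+].[O-]N=O
Why: Nitrosation of the enolised 1,3-dione at C2 by nitrous acid followed by tautomerisation to the oxime, the classical reaction of active methylene compounds.

Step 24
Reactants: 33 2-(hydroxyimino)cyclopentane-1,3-dione
Product: 34 2-amino-3-hydroxycyclopent-2-en-1-one hydrochloride
Conditions: H2 (1 atm), Pd/C, HCl (1.1 equiv), EtOH, 25 °C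
Reagents that add atoms: hydrogen chloride, Cl
Why: Catalytic hydrogenation of an α-oximino ketone to the α-amino ketone, trapped as the hydrochloride of the stable enol tautomer so that it cannot self-condense.

Step 25
Reactants: 31 (2E,4E)-6-(diethoxyphosphoryl)hexa-2,4-dienoic acid; 34 2-amino-3-hydroxycyclopent-2-en-1-one hydrochloride
Product: 35 diethyl {(2E,4E)-6-[(2-hydroxy-5-oxocyclopent-1-en-1-yl)amino]-6-oxohexa-2,4-dien-1-yl}phosphonate
Conditions: EDC·HCl, HOBt, N-methylmorpholine, DMF, 0 to 25 °C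
Reagents that add atoms: none
Why: Carbodiimide amide coupling through the HOBt active ester, in which any O-acylation of the enol should be funnelled to the amide by O-to-N acyl transfer.

Step 26
Reactants: 27 (2E,4E,6R)-N-(3-chloro-4-formyl-2-hydroxy-5-methoxyphenyl)-2,4,6-trimethyldeca-2,4-dienamide; 35 diethyl {(2E,4E)-6-[(2-hydroxy-5-oxocyclopent-1-en-1-yl)amino]-6-oxohexa-2,4-dien-1-yl}phosphonate
Product: 37 (2E,4E,6R)-N-[3-chloro-2-hydroxy-4-{(1E,3E,5E)-7-[(2-hydroxy-5-oxocyclopent-1-en-1-yl)amino]-7-oxohepta-1,3,5-trien-1-yl}-5-methoxyphenyl]-2,4,6-trimethyldeca-2,4-dienamide, via lithiated phosphonate 36 (not isolated)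
Conditions: 35 (1.5 equiv), LiN(SiMe3)2 (3.1 equiv per 35), THF, −78 °C; then 27 pre-treated with LiN(SiMe3)2 (1 equiv), −78 to 0 °C; aq. NH4Cl
Reagents that add atoms: none
Why: Vinylogous Horner–Wadsworth–Emmons olefination, in which excess base first turns the enol and amide of 35 into inert anions and then forms the phosphonate carbanion, which adds through its α-carbon to the non-enolisable aldehyde and loses diethyl phosphate to give the E-alkene expected for a stabilised phosphonate.

Step 27
Reactants: 37 (2E,4E,6R)-N-[3-chloro-2-hydroxy-4-{(1E,3E,5E)-7-[(2-hydroxy-5-oxocyclopent-1-en-1-yl)amino]-7-oxohepta-1,3,5-trien-1-yl}-5-methoxyphenyl]-2,4,6-trimethyldeca-2,4-dienamide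
Product: 38 chinikomycin B
Conditions: PhI(OAc)2 (1.1 equiv), MeCN/H2O, 0 °C
Reagents that add atoms: water, O
Why: Oxidative demethylation of a 4-methoxyphenol by a trivalent iodine reagent, in which the phenol is oxidised, water adds at C4 and methanol is lost to give the 1,4-quinone, and the electron-rich phenol should react much faster than the polyenes or the enolised dione.

Compound list
1 | 2-chloro-4-methoxyphenol | COc1ccc(O)c(Cl)c1 | starting material
2 | tert-butyl(2-chloro-4-methoxyphenoxy)dimethylsilane | COc1ccc(O[Si](C)(C)C(C)(C)C)c(Cl)c1 | intermediate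
3 | [3-(TBSO)-2-chloro-6-methoxyphenyl]lithium | [Li]c1c(Cl)c(O[Si](C)(C)C(C)(C)C)ccc1OC | intermediate (not isolated)
4 | 3-(TBSO)-2-chloro-6-methoxybenzaldehyde | COc1ccc(O[Si](C)(C)C(C)(C)C)c(Cl)c1C=O | intermediate
5 | [3-(TBSO)-2-chloro-6-methoxyphenyl]methanol | COc1ccc(O[Si](C)(C)C(C)(C)C)c(Cl)c1CO | intermediate
6 | tert-butyl{2-chloro-4-methoxy-3-[(TBSO)methyl]phenoxy}dimethylsilane | COc1ccc(O[Si](C)(C)C(C)(C)C)c(Cl)c1CO[Si](C)(C)C(C)(C)C | intermediate
7 | 2-chloro-4-methoxy-3-[(TBSO)methyl]phenol | COc1ccc(O)c(Cl)c1CO[Si](C)(C)C(C)(C)C | intermediate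
8 | 2-chloro-4-methoxy-3-[(TBSO)methyl]phenyl 1H-imidazole-1-carboxylate | COc1ccc(OC(=O)n2ccnc2)c(Cl)c1CO[Si](C)(C)C(C)(C)C | intermediate (not isolated)
9 | 2-chloro-4-methoxy-3-[(TBSO)methyl]phenyl N-hydroxycarbamate | COc1ccc(OC(=O)NO)c(Cl)c1CO[Si](C)(C)C(C)(C)C | intermediate
10 | 2-chloro-4-methoxy-3-[(tert-butyldimethylsilyloxy)methyl]phenyl N-tosyloxycarbamate | COc1ccc(OC(=O)NOS(=O)(=O)c2ccc(C)cc2)c(Cl)c1CO[Si](C)(C)C(C)(C)C | intermediate
11 | 7-chloro-5-methoxy-6-[(tert-butyldimethylsilyloxy)methyl]-1,3-benzoxazol-2(3H)-one | COc1cc2NC(=O)Oc2c(Cl)c1CO[Si](C)(C)C(C)(C)C | intermediate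
12 | 6-amino-2-chloro-4-methoxy-3-[(TBSO)methyl]phenol | COc1cc(N)c(O)c(Cl)c1CO[Si](C)(C)C(C)(C)C | intermediate
13 | (R)-4-benzyloxazolidin-2-one | O=C1N[C@H](Cc2ccccc2)CO1 | starting material
14 | hexanoyl chloride | CCCCCC(=O)Cl | starting material
15 | (R)-4-benzyl-3-lithiooxazolidin-2-one | [Li]N1[C@H](Cc2ccccc2)COC1=O | intermediate (not isolated)
16 | (R)-4-benzyl-3-hexanoyloxazolidin-2-one | CCCCCC(=O)N1[C@H](Cc2ccccc2)COC1=O | intermediate
17 | sodium (Z)-enolate of 16 | CCCC/C=C(\[O-])N1[C@H](Cc2ccccc2)COC1=O.[Na+] | intermediate (not isolated)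
18 | (R)-4-benzyl-3-[(2R)-2-methylhexanoyl]oxazolidin-2-one | CCCC[C@@H](C)C(=O)N1[C@H](Cc2ccccc2)COC1=O | intermediate
19 | (R)-2-methylhexan-1-ol | CCCC[C@@H](C)CO | intermediate
20 | (R)-2-methylhexanal | CCCC[C@@H](C)C=O | intermediate
21 | (2E,4R)-2,4-dimethyloct-2-enal | CCCC[C@@H](C)/C=C(\C)C=O | intermediate
22 | ethyl (2E,4E,6R)-2,4,6-trimethyldeca-2,4-dienoate | CCCC[C@@H](C)/C=C(C)/C=C(\C)C(=O)OCC | intermediate
23 | (2E,4E,6R)-2,4,6-trimethyldeca-2,4-dienoic acid | CCCC[C@@H](C)/C=C(C)/C=C(\C)C(=O)O | intermediate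
24 | (2E,4E,6R)-2,4,6-trimethyldeca-2,4-dienoyl chloride | CCCC[C@@H](C)/C=C(C)/C=C(\C)C(=O)Cl | intermediate (not isolated)
25 | (2E,4E,6R)-N-{3-chloro-2-hydroxy-5-methoxy-4-[(TBSO)methyl]phenyl}-2,4,6-trimethyldeca-2,4-dienamide | CCCC[C@@H](C)/C=C(C)/C=C(\C)C(=O)Nc1cc(OC)c(CO[Si](C)(C)C(C)(C)C)c(Cl)c1O | intermediate
26 | (2E,4E,6R)-N-[3-chloro-2-hydroxy-4-(hydroxymethyl)-5-methoxyphenyl]-2,4,6-trimethyldeca-2,4-dienamide | CCCC[C@@H](C)/C=C(C)/C=C(\C)C(=O)Nc1cc(OC)c(CO)c(Cl)c1O | intermediate
27 | (2E,4E,6R)-N-(3-chloro-4-formyl-2-hydroxy-5-methoxyphenyl)-2,4,6-trimethyldeca-2,4-dienamide | CCCC[C@@H](C)/C=C(C)/C=C(\C)C(=O)Nc1cc(OC)c(C=O)c(Cl)c1O | intermediate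
28 | ethyl (2E,4E)-hexa-2,4-dienoate (ethyl sorbate) | CCOC(=O)/C=C/C=C/C | starting material
29 | ethyl (2E,4E)-6-bromohexa-2,4-dienoate | CCOC(=O)/C=C/C=C/CBr | intermediate
30 | ethyl (2E,4E)-6-(diethoxyphosphoryl)hexa-2,4-dienoate | CCOC(=O)/C=C/C=C/CP(=O)(OCC)OCC | intermediate
31 | (2E,4E)-6-(diethoxyphosphoryl)hexa-2,4-dienoic acid | OC(=O)/C=C/C=C/CP(=O)(OCC)OCC | intermediate
32 | cyclopentane-1,3-dione | O=C1CCC(=O)C1 | starting material
33 | 2-(hydroxyimino)cyclopentane-1,3-dione | ON=C1C(=O)CCC1=O | intermediate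
34 | 2-amino-3-hydroxycyclopent-2-en-1-one hydrochloride | Cl.NC1=C(O)CCC1=O | intermediate
35 | diethyl {(2E,4E)-6-[(2-hydroxy-5-oxocyclopent-1-en-1-yl)amino]-6-oxohexa-2,4-dien-1-yl}phosphonate | CCOP(=O)(OCC)C/C=C/C=C/C(=O)NC1=C(O)CCC1=O | intermediate
36 | trilithium salt of 35 (enolate, amidate and phosphonate carbanion) | [Li+].[Li+].[Li+].CCOP(=O)(OCC)[CH-]/C=C/C=C/C(=O)[N-]C1=C([O-])CCC1=O | intermediate (not isolated)
37 | (2E,4E,6R)-N-[3-chloro-2-hydroxy-4-{(1E,3E,5E)-7-[(2-hydroxy-5-oxocyclopent-1-en-1-yl)amino]-7-oxohepta-1,3,5-trien-1-yl}-5-methoxyphenyl]-2,4,6-trimethyldeca-2,4-dienamide | CCCC[C@@H](C)/C=C(C)/C=C(\C)C(=O)Nc1cc(OC)c(/C=C/C=C/C=C/C(=O)NC2=C(O)CCC2=O)c(Cl)c1O | intermediate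
38 | chinikomycin B | CCCC[C@@H](C)/C=C(C)/C=C(\C)C(=O)NC1=CC(=O)C(/C=C/C=C/C=C/C(=O)NC2=C(O)CCC2=O)=C(Cl)C1=O | target

Total step count: 27
Longest linear sequence: 14 steps (steps 1–9, 17, 18, 19, 26, 27)

Three steps most likely to fail

Step 8. The deprotonated carbamate may fragment by expelling the aryloxide, or the nitrenoid may abstract hydrogen and end as the primary carbamate before it adds to the crowded, only moderately activated ring. The fallback sets out from phenol 7 and comes back at aminophenol 12. Nitration with tert-butyl nitrite in THF at 25 °C proceeds through the aryl nitrite and is therefore directed to the only open carbon next to the hydroxyl group (C2); it should give 2-chloro-4-methoxy-6-nitro-3-[(TBSO)methyl]phenol F1. Reduction of the nitro group with Fe powder and NH4Cl in aqueous ethanol, which spares the aryl chloride and the silyl ether, then gives 12.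

Step 26. Proton transfer among the several acidic sites may quench the phosphonate carbanion before it adds to the hindered aldehyde, and the geometry of the dienyl unit may scramble in the delocalised anion. The fallback sets out from aldehyde 27 and phosphonate ester 30 and comes back at 37. Olefination of 27 (as its lithium phenoxide) with the anion of 30 (LiN(SiMe3)2, THF, −78 to 0 °C), a reagent without acidic heteroatom sites, should give ethyl (2E,4E,6E)-7-[2-chloro-3-hydroxy-6-methoxy-4-{[(2E,4E,6R)-2,4,6-trimethyldeca-2,4-dienoyl]amino}phenyl]hepta-2,4,6-trienoate F2. Saponification with LiOH in THF/H2O gives (2E,4E,6E)-7-[2-chloro-3-hydroxy-6-methoxy-4-{[(2E,4E,6R)-2,4,6-trimethyldeca-2,4-dienoyl]amino}phenyl]hepta-2,4,6-trienoic acid F3, and coupling of this acid with amine hydrochloride 34 (EDC·HCl, HOBt, N-methylmorpholine, DMF) gives 37.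

Step 27. The iodine oxidant may attack the enolised dione or the triene as well as the phenol, leading to over-oxidation of the finished molecule. The fallback sets out from aldehyde 27 and comes back at target 38; it fixes the oxidation level before the sensitive groups are present and ends with a mild hydroquinone oxidation.
- BCl3 (CH2Cl2, −78 to 0 °C) cleaves the methyl ether ortho to the formyl group through a boron chelate and should give (2E,4E,6R)-N-(3-chloro-4-formyl-2,5-dihydroxyphenyl)-2,4,6-trimethyldeca-2,4-dienamide F4.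
- TBSOTf and 2,6-lutidine give (2E,4E,6R)-N-[3-chloro-4-formyl-2,5-bis(TBSO)phenyl]-2,4,6-trimethyldeca-2,4-dienamide F5.
- Olefination with lithiated phosphonate 36 as in step 26 gives (2E,4E,6R)-N-[3-chloro-2,5-bis(TBSO)-4-{(1E,3E,5E)-7-[(2-hydroxy-5-oxocyclopent-1-en-1-yl)amino]-7-oxohepta-1,3,5-trien-1-yl}phenyl]-2,4,6-trimethyldeca-2,4-dienamide F6.
- HF·pyridine in THF gives (2E,4E,6R)-N-[3-chloro-2,5-dihydroxy-4-{(1E,3E,5E)-7-[(2-hydroxy-5-oxocyclopent-1-en-1-yl)amino]-7-oxohepta-1,3,5-trien-1-yl}phenyl]-2,4,6-trimethyldeca-2,4-dienamide F7, which Ag2O in THF at 25 °C oxidises to 38.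

Further compounds
F1 | step 8 | 2-chloro-4-methoxy-6-nitro-3-[(TBSO)methyl]phenol | COc1cc([N+](=O)[O-])c(O)c(Cl)c1CO[Si](C)(C)C(C)(C)C
F2 | step 26 | ethyl (2E,4E,6E)-7-[2-chloro-3-hydroxy-6-methoxy-4-{[(2E,4E,6R)-2,4,6-trimethyldeca-2,4-dienoyl]amino}phenyl]hepta-2,4,6-trienoate | CCCC[C@@H](C)/C=C(C)/C=C(\C)C(=O)Nc1cc(OC)c(/C=C/C=C/C=C/C(=O)OCC)c(Cl)c1O
F3 | step 26 | (2E,4E,6E)-7-[2-chloro-3-hydroxy-6-methoxy-4-{[(2E,4E,6R)-2,4,6-trimethyldeca-2,4-dienoyl]amino}phenyl]hepta-2,4,6-trienoic acid | CCCC[C@@H](C)/C=C(C)/C=C(\C)C(=O)Nc1cc(OC)c(/C=C/C=C/C=C/C(=O)O)c(Cl)c1O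
F4 | step 27 | (2E,4E,6R)-N-(3-chloro-4-formyl-2,5-dihydroxyphenyl)-2,4,6-trimethyldeca-2,4-dienamide | CCCC[C@@H](C)/C=C(C)/C=C(\C)C(=O)Nc1cc(O)c(C=O)c(Cl)c1O
F5 | step 27 | (2E,4E,6R)-N-[3-chloro-4-formyl-2,5-bis(TBSO)phenyl]-2,4,6-trimethyldeca-2,4-dienamide | CCCC[C@@H](C)/C=C(C)/C=C(\C)C(=O)Nc1cc(O[Si](C)(C)C(C)(C)C)c(C=O)c(Cl)c1O[Si](C)(C)C(C)(C)C
F6 | step 27 | (2E,4E,6R)-N-[3-chloro-2,5-bis(TBSO)-4-{(1E,3E,5E)-7-[(2-hydroxy-5-oxocyclopent-1-en-1-yl)amino]-7-oxohepta-1,3,5-trien-1-yl}phenyl]-2,4,6-trimethyldeca-2,4-dienamide | CCCC[C@@H](C)/C=C(C)/C=C(\C)C(=O)Nc1cc(O[Si](C)(C)C(C)(C)C)c(/C=C/C=C/C=C/C(=O)NC2=C(O)CCC2=O)c(Cl)c1O[Si](C)(C)C(C)(C)C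
F7 | step 27 | (2E,4E,6R)-N-[3-chloro-2,5-dihydroxy-4-{(1E,3E,5E)-7-[(2-hydroxy-5-oxocyclopent-1-en-1-yl)amino]-7-oxohepta-1,3,5-trien-1-yl}phenyl]-2,4,6-trimethyldeca-2,4-dienamide | CCCC[C@@H](C)/C=C(C)/C=C(\C)C(=O)Nc1cc(O)c(/C=C/C=C/C=C/C(=O)NC2=C(O)CCC2=O)c(Cl)c1O
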